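I began from amounts, not curves: one target costs two reagent, one for the open intermediate and one for the second intermediate.

the same everywhere: starting material 0.60 M; partner 1.08 M
- red: reagent 0.33 M; run made earlier
- blue: reagent 1.3 M; run made earlier
- flask: reagent 0.660 M; time 50 min

| red: time / min | red: target / % | blue: time / min | blue: target / % |
|---|---|---|---|
| 1.00 | 3 | 1.00 | 12 |
| 1.50 | 4 | 1.50 | 17 |
| 3.00 | 1 | 3.00 | 37 |
| 5.00 | 5 | 5.00 | 41 |
| 10.0 | 1 | 10.0 | 31 |
| 15.0 | 4 | 15.0 | 18 |
| 30.0 | 0 | 30.0 | 7 |

(readings scatter by 2 percentage points)

- amounts and yields of target count idle adduct too
- the numbers in the tables scatter with a standard deviation of 2 percentage points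
- what may be going on: target <-> isomer of the product; reagent + partner -> second intermediate; starting material + reagent -> open intermediate; reagent + target <-> idle adduct; open intermediate + second intermediate -> target

1. when, up to 50 min, the flask holds most target
2. the amount of target, in percent of the starting material charged, at that time

In the flask that cost gave a ceiling of 55.0 % of the starting material charged, with the reagent as limiting reagent, since its charge was less than two per starting material. For a floor I took c(reagent) − c(starting material), 0.0600 M in the flask, and called it the spare reagent: the starting material cannot take more reagent than its own charge, so, assuming that the reagent is used up in the end, with none held as idle adduct, and that the second intermediate made from the spare reagent meets open intermediate, I estimated a floor of 10.0 % under what passes through target.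

Blue's spare reagent, 0.700 M, exceeded its charge of starting material, so its whole charge could pass through, and I took its top reading of 41 % at 5.00 min, scatter included, as the share standing as target at the peak. I assumed that share held in the flask, which gave an estimated bracket for the flask's peak between 4.10 % and 22.6 %. My own figure was the geometric middle, 9.62 %, at a time between 3.00 min and 10.0 min, as in blue.

The forecast, 14 % at 4.5 min, began from “Target needs two reagent equivalents per starting material”; it lay inside my bracket  and above my middle.

The flask held most target at 3.89 min, earlier than forecast, with 11.7 %, less than forecast.

    target ⇌ isomer of the product (K = 24.0, k = 0.00340 s⁻¹)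
    reagent + partner → second intermediate (k = 0.00850 M⁻¹ s⁻¹)
    starting material + reagent → open intermediate (k = 0.130 M⁻¹ s⁻¹)
    reagent + target ⇌ idle adduct, settled at all times (K = 2.10 M⁻¹)
    open intermediate + second intermediate → target (k = 0.0180 M⁻¹ s⁻¹)

At 50.0 min the flask's reagent stood at 0 %, with isomer of the product at 21.8 % and target at 0.910 %, together 22.7 % passed through, above the floor of 10.0 %. In the neighbour flask with 1.7 M of reagent the spare reagent came to 1.10 M, above its 0.60 M of starting material, so the floor was the whole charge, and at 50.0 min that flask held isomer of the product at 95.5 % and target at 4.49 %.

The readings come from a simulation on assumed constants.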